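**Plan**

1. Retrosynthesis (quinone locants: C1(=O), C2 henicosyl, C3 methyl, C4(=O), C5 H, C6 OMe): the C3–CH3 bond is cut first, then the ring bonds C3–C4 and C6–C1 together, which leaves two three-carbon pieces.
2. Enabling feature: the ring C1–C6 is two O=C–C=C triads joined head to tail, C1(=O)–C2=C3 and C4(=O)–C5=C6(OMe). The first is stored in the strained three-membered ring of 2-henicosylcyclopropenone 5 (a latent cis-β-acylvinyl carbanion), the second in the β-lithiated β-methoxyacrylamide made from 9.
3. Forward: docosan-1-ol gives docosanal, tricos-1-yne and 5, so C1 of the C22 alcohol becomes ring carbon C2 and the intact C21 chain is in place before any ring exists; methyl (E)-3-methoxyacrylate gives diethylamide 9.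
4. The only ring of the target, the quinone, then arises in one anionic [3+3] cascade at its final oxidation level. The temporary three-membered ring and the NEt2 group are consumed in that step, and the C3 methyl is added last by radical C–H methylation.
5. Stereochemistry: the target has no stereocentre; the only geometric demand, cis-disposed reacting ends in both triads, is met by amide-directed cis-lithiation and by the cyclopropenone ring itself.

Key step: step 6

**Route**

Step 1
Reactants: 1 docosan-1-ol
Product: 2 docosanal
Conditions: TEMPO (10 mol %), PhI(OAc)2 (1.1 equiv), CH2Cl2, 30 °C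
Reagents that add atoms: none
Why: Oxoammonium-mediated (TEMPO/PhI(OAc)2) oxidation of a primary alcohol, which should stop at the aldehyde without over-oxidation.

Step 2
Reactants: 2 docosanal
Product: 3 tricos-1-yne
Conditions: dimethyl (1-diazo-2-oxopropyl)phosphonate (1.3 equiv), K2CO3 (2 equiv), MeOH/THF 1:1, 25 °C
Reagents that add atoms: dimethyl (1-diazo-2-oxopropyl)phosphonate, CC(=O)C(=[N+]=[N-])P(=O)(OC)OC
Why: Ohira–Bestmann variant of the Seyferth–Gilbert homologation, a one-carbon extension in which the former aldehyde carbon should become the internal alkyne carbon that carries the C21 chain.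

Step 3
Reactants: 3 tricos-1-yne
Product: 5 2-henicosylcycloprop-2-en-1-one, via 3,3-difluoro-1-henicosylcycloprop-1-ene 4 (not isolated)
Conditions: Me3SiCF3 (2.5 equiv), NaI (0.5 equiv), THF, 110 °C (sealed tube); then Amberlyst-15, acetone/H2O, 25 °C
Reagents that add atoms: (trifluoromethyl)trimethylsilane, C[Si](C)(C)C(F)(F)F; water, O
Why: [2+1] cycloaddition of difluorocarbene to the alkyne followed by hydrolysis of the gem-difluorocyclopropene through the fluorocyclopropenium ion, an established entry to monoalkylcyclopropenones.

Step 4
Reactants: 6 methyl (E)-3-methoxyprop-2-enoate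
Product: 7 (E)-3-methoxyprop-2-enoic acid
Conditions: NaOH (1.1 equiv), H2O/MeOH, 25 °C; then HCl to pH 2, 0 °C
Reagents that add atoms: sodium hydroxide, [Na+].[OH-]
Why: Saponification (acyl substitution) of the ester, which should leave the β-methoxy enol ether and the E geometry untouched if the acidification is cold and brief.

Step 5
Reactants: 7 (E)-3-methoxyprop-2-enoic acid
Product: 9 (E)-N,N-diethyl-3-methoxyprop-2-enamide, via (E)-3-methoxyprop-2-enoyl chloride 8 (not isolated)
Conditions: (COCl)2 (1.2 equiv), DMF (cat.), CH2Cl2, 0 to 25 °C, evaporate; then Et2NH (1.05 equiv), K2CO3 (2 equiv), CH2Cl2, −20 °C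
Reagents that add atoms: diethylamine, CCNCC
Why: Acid chloride formation and N-acylation of a secondary amine, in which attack at the acyl chloride should outrun conjugate displacement of the β-methoxy group at low temperature with one equivalent of amine.

Step 6
Reactants: 9 (E)-N,N-diethyl-3-methoxyprop-2-enamide; 5 2-henicosylcycloprop-2-en-1-one
Product: 14 2-henicosyl-6-methoxycyclohexa-2,5-diene-1,4-dione, via lithiated amide 10 (not isolated), via cyclopropenolate 11 (not isolated), via acylvinyllithium 12 (not isolated), via hemiaminal alkoxide 13 (not isolated)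
Conditions: 9 (1.1 equiv), s-BuLi (1.05 equiv), TMEDA (1.1 equiv), THF, −90 °C; then 5 (1.0 equiv) in THF, −90 to −20 °C; then cold 1 M HCl
Reagents that add atoms: none
Why: Proposed new method: s-BuLi/TMEDA should remove the vinylic hydrogen of 9 that is geminal to OMe and cis to the amide carbonyl (the diethylamide directs and itself resists the base), and the chelated vinyllithium 10 should add to the carbonyl of 5 to give cyclopropenolate 11, whose strain-driven retro-addition cleaves the bond between the carbinol carbon and the unsubstituted ring CH to give the β-acylvinyllithium 12; 12 then closes the six-membered ring by 6-exo-trig attack on the amide carbonyl to give the tetrahedral adduct 13, which loses diethylamine on acidic work-up, so the net event is a [3+3] union of two O=C–C=C triads that forms C6–C1 first and C3–C4 second. The closest known reaction types are the addition of β-lithiated β-methoxyacrylic acid derivatives to ketones (tetronate synthesis), the alkoxide- or hydroxide-induced opening of cyclopropenones to cis-acrylic acid derivatives through a vinyl carbanion, and the Parham-type cyclisation of a vinyllithium onto a diethylamide. No stereocentre is created (those of 11 and 13 are transient), and the two cis relationships needed for closure follow from the lithiation cis to the amide in 10 and from the ring of 5, which leaves the carbanion of 12 on the same side of the double bond as the new ketone. The step needs carbonyl addition instead of deprotonation of the ring C–H of 5 (low temperature, hard lithium reagent), ring opening toward the CH carbon instead of the chain-bearing carbon (the less substituted vinyl carbanion is the more stable), and C- instead of O-acylation (the tertiary amide is inert to the alkoxide of 11, accepts the carbanion of 12 and stops at 13, so lactonisation and double addition are excluded).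

Step 7
Reactants: 14 2-henicosyl-6-methoxycyclohexa-2,5-diene-1,4-dione
Product: 15 2-henicosyl-6-methoxy-3-methylcyclohexa-2,5-diene-1,4-dione
Conditions: AcOH (10 equiv), AgNO3 (0.3 equiv), (NH4)2S2O8 (2 equiv), MeCN/H2O/PhCF3, 70 °C
Reagents that add atoms: acetic acid, CC(=O)O
Why: Minisci-type decarboxylative radical C–H alkylation of a quinone, in which the nucleophilic methyl radical should add to the unsubstituted C3 of the electron-poor enedione double bond and not to C5, the β-carbon of the methoxy enone, before reoxidation to the quinone.

**Compound list**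

1 | docosan-1-ol | CCCCCCCCCCCCCCCCCCCCCCO | starting material
2 | docosanal | CCCCCCCCCCCCCCCCCCCCCC=O | intermediate
3 | tricos-1-yne | CCCCCCCCCCCCCCCCCCCCCC#C | intermediate
4 | 3,3-difluoro-1-henicosylcycloprop-1-ene | CCCCCCCCCCCCCCCCCCCCCC1=CC1(F)F | intermediate (not isolated)
5 | 2-henicosylcycloprop-2-en-1-one | CCCCCCCCCCCCCCCCCCCCCC1=CC1=O | intermediate
6 | methyl (E)-3-methoxyprop-2-enoate | CO/C=C/C(=O)OC | starting material
7 | (E)-3-methoxyprop-2-enoic acid | CO/C=C/C(=O)O | intermediate
8 | (E)-3-methoxyprop-2-enoyl chloride | CO/C=C/C(=O)Cl | intermediate (not isolated)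
9 | (E)-N,N-diethyl-3-methoxyprop-2-enamide | CO/C=C/C(=O)N(CC)CC | intermediate
10 | (E)-N,N-diethyl-3-lithio-3-methoxyprop-2-enamide (lithiated amide, lithium cis to the amide carbonyl) | CO/C([Li])=C/C(=O)N(CC)CC | intermediate (not isolated)
11 | lithium 1-[(E)-3-(diethylamino)-1-methoxy-3-oxoprop-1-en-1-yl]-2-henicosylcycloprop-2-en-1-olate (cyclopropenolate, racemic) | CCCCCCCCCCCCCCCCCCCCCC1=CC1(O[Li])/C(OC)=C\C(=O)N(CC)CC | intermediate (not isolated)
12 | (2E,5Z)-N,N-diethyl-5-henicosyl-6-lithio-3-methoxy-4-oxohexa-2,5-dienamide (acylvinyllithium) | [Li]/C=C(CCCCCCCCCCCCCCCCCCCCC)\C(=O)/C(OC)=C\C(=O)N(CC)CC | intermediate (not isolated)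
13 | lithium 1-(diethylamino)-3-henicosyl-5-methoxy-4-oxocyclohexa-2,5-dien-1-olate (hemiaminal alkoxide, racemic) | CCCCCCCCCCCCCCCCCCCCCC1=CC(O[Li])(N(CC)CC)C=C(OC)C1=O | intermediate (not isolated)
14 | 2-henicosyl-6-methoxycyclohexa-2,5-diene-1,4-dione | CCCCCCCCCCCCCCCCCCCCCC1=CC(=O)C=C(OC)C1=O | intermediate
15 | 2-henicosyl-6-methoxy-3-methylcyclohexa-2,5-diene-1,4-dione | CCCCCCCCCCCCCCCCCCCCCC1=C(C)C(=O)C=C(OC)C1=O | target

**Step count and risks**

Total steps: 7. Longest linear sequence: 5 steps (1 → 2 → 3 → 5 → 14 → 15; steps 1, 2, 3, 6, 7).

Steps most likely to fail: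

1. Step 6 (the proposed new method). What may go wrong: proton transfer from the ring C–H of 5 to the vinyllithium in place of carbonyl addition; a cyclopropenolate that does not fragment before 10 decomposes; or fragmentation toward the chain-bearing ring carbon. Fallback with known chemistry, setting out from docosanal 2 and returning at quinone 14, builds the ring by the classical alkylresorcinol route instead. Aldol condensation of 2 with acetone (NaOH, H2O/acetone) should give (E)-pentacos-3-en-2-one F1. Michael addition of dimethyl malonate and Claisen ring closure (NaOMe, MeOH, reflux) should give methyl 6-henicosyl-2,4-dioxocyclohexane-1-carboxylate F2. Bromination, dehydrobromination and loss of the ester group (Br2, DMF, 0 to 150 °C) should give 5-henicosylbenzene-1,3-diol F3. Mono-O-methylation (Me2SO4, 1 equiv, K2CO3, acetone) should give 3-henicosyl-5-methoxyphenol F4, and oxidation at the free para position of the phenol with K2[ON(SO3)2] (KH2PO4 buffer, acetone/H2O) should give 14.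

2. Step 7. What may go wrong: radical attack spread over both ring CH positions, slow decarboxylation of acetic acid, and oxidative loss of the lipophilic quinone. The fallback sets out from 14 and returns at 15, replacing the radical step by arene chemistry. Reduction with Na2S2O4 (Et2O/H2O) should give 2-henicosyl-6-methoxybenzene-1,4-diol F5, and O-methylation (Me2SO4, K2CO3, acetone) should give 1-henicosyl-2,3,5-trimethoxybenzene F6. Electrophilic bromination (NBS, MeCN) is expected at the one ring CH that is para to a methoxy group and not flanked by two of them, giving 2-bromo-3-henicosyl-1,4,5-trimethoxybenzene F7. Bromine–lithium exchange (n-BuLi, THF, −78 °C) to (2-henicosyl-3,4,6-trimethoxyphenyl)lithium F8 and quenching with MeI should give 3-henicosyl-1,4,5-trimethoxy-2-methylbenzene F9. Oxidative demethylation of the para-dimethoxy pair with (NH4)2Ce(NO3)6 (MeCN/H2O, 0 °C) should give 15.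

3. Step 3. What may go wrong: silylation of the acetylenic C–H in place of carbene transfer, and oligomerisation of the monoalkylcyclopropenone during the acidic hydrolysis. The fallback sets out from docosan-1-ol 1 and returns at 5 without any carbene. Appel bromination (CBr4, PPh3, CH2Cl2) should give 1-bromodocosane F10. Its Grignard reagent docosylmagnesium bromide F11 (Mg, THF) should be acylated by N-methoxy-N-methylacetamide to tetracosan-2-one F12. Acid-catalysed α,α′-dibromination (Br2, HBr cat., AcOH) should give 1,3-dibromotetracosan-2-one F13, and double dehydrobromination with Et3N (CH2Cl2, 0 °C; Favorskii-type 1,3-elimination, then loss of the second HBr) should give 5.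

**Further compounds**

F1 | step 6 | (E)-pentacos-3-en-2-one | CCCCCCCCCCCCCCCCCCCCC/C=C/C(C)=O
F2 | step 6 | methyl 6-henicosyl-2,4-dioxocyclohexane-1-carboxylate (racemic mixture of diastereomers and enol forms) | CCCCCCCCCCCCCCCCCCCCCC1CC(=O)CC(=O)C1C(=O)OC
F3 | step 6 | 5-henicosylbenzene-1,3-diol | CCCCCCCCCCCCCCCCCCCCCc1cc(O)cc(O)c1
F4 | step 6 | 3-henicosyl-5-methoxyphenol | CCCCCCCCCCCCCCCCCCCCCc1cc(O)cc(OC)c1
F5 | step 7 | 2-henicosyl-6-methoxybenzene-1,4-diol | CCCCCCCCCCCCCCCCCCCCCc1cc(O)cc(OC)c1O
F6 | step 7 | 1-henicosyl-2,3,5-trimethoxybenzene | CCCCCCCCCCCCCCCCCCCCCc1cc(OC)cc(OC)c1OC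
F7 | step 7 | 2-bromo-3-henicosyl-1,4,5-trimethoxybenzene | CCCCCCCCCCCCCCCCCCCCCc1c(Br)c(OC)cc(OC)c1OC
F8 | step 7 | (2-henicosyl-3,4,6-trimethoxyphenyl)lithium | CCCCCCCCCCCCCCCCCCCCCc1c([Li])c(OC)cc(OC)c1OC
F9 | step 7 | 3-henicosyl-1,4,5-trimethoxy-2-methylbenzene | CCCCCCCCCCCCCCCCCCCCCc1c(C)c(OC)cc(OC)c1OC
F10 | step 3 | 1-bromodocosane | CCCCCCCCCCCCCCCCCCCCCCBr
F11 | step 3 | docosylmagnesium bromide | CCCCCCCCCCCCCCCCCCCCCC[Mg]Br
F12 | step 3 | tetracosan-2-one | CCCCCCCCCCCCCCCCCCCCCCC(C)=O
F13 | step 3 | 1,3-dibromotetracosan-2-one (racemic) | CCCCCCCCCCCCCCCCCCCCCC(Br)C(=O)CBr
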